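## Retrosynthetic overview

1. Target 27 comes from oxidative demethylation of the 1,4-dimethoxynaphthalene 26, which comes from selective acetylation of diol 25, itself released from acetonide 24.
2. Key disconnection: the CH2–CH2 bond next to the dioxolane, made by α-selective carbonyl allylation of aldehyde 20 (fragment B) with the allylbarium reagent from chloride 13 (fragment A); the carbinol formed is then deoxygenated.
3. Fragment B: geraniol, Sharpless epoxidation, then epoxide hydrolysis with inversion at the tertiary carbon (this sets both stereocentres), then acetonide aldehyde.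
4. Fragment A: 7-bromo-1-tetralone to 7-bromo-1,4-dimethoxy-2-methylnaphthalene, then Heck reaction, E-selective Wittig, reduction and chlorination.
5. Rings: the carbobicycle is bought; its second ring is aromatised (step 3), oxidised to the quinone and masked (steps 4–5); oxirane (step 10) and dioxolane (step 13) are temporary; the quinone ring is unveiled last (step 21).

Assumption: 7-bromo-1-tetralone, geraniol and D-(−)-diethyl tartrate are bought; numbers are given to substrates, intermediates and products, while simple reagents are named on the Conditions and reagent lines.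

## Route

Step 1
Reactants: 1 7-bromo-3,4-dihydronaphthalen-1(2H)-one
Product: 3 7-bromo-2-methyl-3,4-dihydronaphthalen-1(2H)-one (racemic), via lithium enolate 2 (not isolated)
Conditions: LiN(iPr)2 (1.05 equiv), THF, −78 °C; then MeI, −78 °C to 0 °C
Reagents that add atoms: iodomethane, CI
Why: Kinetic enolate alkylation: LiN(iPr)2 deprotonates the only enolisable position (C2) and the lithium enolate is C-methylated by SN2 on MeI, the new stereocentre being racemic and destroyed in step 3.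

Step 2
Reactants: 3 7-bromo-2-methyl-3,4-dihydronaphthalen-1(2H)-one
Product: 4 2,7-dibromo-2-methyl-3,4-dihydronaphthalen-1(2H)-one (racemic)
Conditions: CuBr2 (2.2 equiv), EtOAc/CHCl3 (1:1), reflux
Reagents that add atoms: copper dibromide (CuBr2), [Cu+2].[Br-].[Br-]
Why: Enol-mediated α-bromination of the ketone by divalent copper bromide occurs at the single remaining α-hydrogen (C2), while the deactivated bromoarene ring does not react.

Step 3
Reactants: 4 2,7-dibromo-2-methyl-3,4-dihydronaphthalen-1(2H)-one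
Product: 6 7-bromo-2-methylnaphthalen-1-ol, via dienone tautomer 5 (not isolated)
Conditions: LiBr, Li2CO3, DMF, 130 °C
Reagents that add atoms: none
Why: Base-mediated E2 dehydrobromination gives the cross-conjugated ketone 5, whose tautomerisation to the naphthol is driven by aromatisation of the second ring.

Step 4
Reactants: 6 7-bromo-2-methylnaphthalen-1-ol
Product: 7 7-bromo-2-methylnaphthalene-1,4-dione
Conditions: PhI(OCOCF3)2 (2.2 equiv), MeCN/H2O (2:1), 0 °C
Reagents that add atoms: water, O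
Why: Phenol oxidation by trivalent iodine: the aryloxy-iodane is attacked by water at the free para position (C2 is blocked by methyl) and a second oxidation gives the para-quinone.

Step 5
Reactants: 7 7-bromo-2-methylnaphthalene-1,4-dione
Product: 9 7-bromo-1,4-dimethoxy-2-methylnaphthalene, via hydroquinone 8 (not isolated)
Conditions: Na2S2O4, EtOAc/H2O, rt; then Me2SO4, K2CO3, acetone, reflux
Reagents that add atoms: dimethyl sulfate, COS(=O)(=O)OC
Why: Dithionite reduces the quinone to the hydroquinone, which is O-methylated twice (Williamson ether synthesis) to mask the quinone as a robust dimethyl ether.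

Step 6
Reactants: 9 7-bromo-1,4-dimethoxy-2-methylnaphthalene
Product: 10 3-(5,8-dimethoxy-7-methylnaphthalen-2-yl)propanal
Conditions: allyl alcohol (1.5 equiv), Pd(OAc)2 (3 mol%), Bu4NCl, NaHCO3, DMF, 80 °C
Reagents that add atoms: allyl alcohol, C=CCO
Why: Heck reaction under Jeffery conditions: the aryl group adds to the terminal carbon of allyl alcohol and β-hydride elimination toward the carbinol carbon followed by tautomerisation delivers the saturated aldehyde.

Step 7
Reactants: 10 3-(5,8-dimethoxy-7-methylnaphthalen-2-yl)propanal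
Product: 11 ethyl (2E)-5-(5,8-dimethoxy-7-methylnaphthalen-2-yl)-2-methylpent-2-enoate
Conditions: Ph3P=C(CH3)CO2Et (1.3 equiv), toluene, 80 °C
Reagents that add atoms: ethyl 2-(triphenyl-λ5-phosphanylidene)propanoate, CCOC(=O)C(C)=P(c1ccccc1)(c1ccccc1)c1ccccc1
Why: Wittig olefination with an α-methyl stabilised ylide gives the E trisubstituted enoate (typically above 95:5), which fixes the geometry of the side-chain olefin.

Step 8
Reactants: 11 ethyl (2E)-5-(5,8-dimethoxy-7-methylnaphthalen-2-yl)-2-methylpent-2-enoate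
Product: 12 (2E)-5-(5,8-dimethoxy-7-methylnaphthalen-2-yl)-2-methylpent-2-en-1-ol
Conditions: iBu2AlH (2.5 equiv), CH2Cl2, −78 °C; aq. KNaC4H4O6 work-up
Reagents that add atoms: none
Why: Hydride 1,2-reduction of the conjugated ester by iBu2AlH at low temperature gives the allylic alcohol without touching the olefin geometry.

Step 9
Reactants: 12 (2E)-5-(5,8-dimethoxy-7-methylnaphthalen-2-yl)-2-methylpent-2-en-1-ol
Product: 13 7-[(3E)-5-chloro-4-methylpent-3-en-1-yl]-1,4-dimethoxy-2-methylnaphthalene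
Conditions: PPh3, CCl4, reflux
Reagents that add atoms: tetrachloromethane, ClC(Cl)(Cl)Cl
Why: Appel chlorination: the alkoxyphosphonium ion is displaced by chloride in an SN2 reaction at the primary carbon, so neither allylic transposition nor E/Z isomerisation occurs.

Step 10
Reactants: 14 geraniol
Product: 15 [(2R,3R)-3-methyl-3-(4-methylpent-3-en-1-yl)oxiran-2-yl]methanol
Conditions: t-BuOOH, Ti(OiPr)4 (5 mol%), D-(−)-diethyl tartrate (7 mol%), 4 Å molecular sieves, CH2Cl2, −20 °C
Reagents that add atoms: tert-butyl hydroperoxide, CC(C)(C)OO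
Why: Sharpless asymmetric epoxidation: the titanium tartrate complex binds the allylic alcohol and delivers oxygen only to the 2,3-olefin, D-(−)-tartrate giving the (2R,3R) epoxide (about 95% ee), which sets C7 of the target directly and C6 after inversion in step 12.

Step 11
Reactants: 15 [(2R,3R)-3-methyl-3-(4-methylpent-3-en-1-yl)oxiran-2-yl]methanol
Product: 16 tert-butyl{[(2R,3R)-3-methyl-3-(4-methylpent-3-en-1-yl)oxiran-2-yl]methoxy}diphenylsilane
Conditions: t-BuPh2SiCl, imidazole, CH2Cl2, 0 °C to rt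
Reagents that add atoms: tert-butyl(chloro)diphenylsilane, CC(C)(C)[Si](Cl)(c1ccccc1)c1ccccc1
Why: Imidazole-mediated silylation protects the primary alcohol as a bulky silyl ether that survives the acid of steps 12 and 13.

Step 12
Reactants: 16 tert-butyl{[(2R,3R)-3-methyl-3-(4-methylpent-3-en-1-yl)oxiran-2-yl]methoxy}diphenylsilane
Product: 17 (2R,3S)-1-{[tert-butyl(diphenyl)silyl]oxy}-3,7-dimethyloct-6-ene-2,3-diol
Conditions: HClO4 (5% aq., cat.), THF/H2O, 0 °C
Reagents that add atoms: water, O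
Why: Acid-catalysed epoxide hydrolysis: water attacks the protonated epoxide at the tertiary carbon with inversion while the C2–O bond is kept, which gives the (2R,3S) diol carrying both stereocentres of the target.

Step 13
Reactants: 17 (2R,3S)-1-{[tert-butyl(diphenyl)silyl]oxy}-3,7-dimethyloct-6-ene-2,3-diol
Product: 18 tert-butyl{[(4R,5S)-2,2,5-trimethyl-5-(4-methylpent-3-en-1-yl)-1,3-dioxolan-4-yl]methoxy}diphenylsilane
Conditions: Me2C(OMe)2, TsOH·H2O (cat.), acetone, rt
Reagents that add atoms: 2,2-dimethoxypropane, COC(C)(C)OC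
Why: Acid-catalysed transacetalisation ties the secondary/tertiary diol into a dioxolane that withstands the organometallic and radical steps.

Step 14
Reactants: 18 tert-butyl{[(4R,5S)-2,2,5-trimethyl-5-(4-methylpent-3-en-1-yl)-1,3-dioxolan-4-yl]methoxy}diphenylsilane
Product: 19 [(4R,5S)-2,2,5-trimethyl-5-(4-methylpent-3-en-1-yl)-1,3-dioxolan-4-yl]methanol
Conditions: Bu4NF, THF, rt
Reagents that add atoms: none
Why: Fluoride-mediated desilylation (strong Si–F bond) frees the primary alcohol, the acetonide being inert.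

Step 15
Reactants: 19 [(4R,5S)-2,2,5-trimethyl-5-(4-methylpent-3-en-1-yl)-1,3-dioxolan-4-yl]methanol
Product: 20 (4S,5S)-2,2,5-trimethyl-5-(4-methylpent-3-en-1-yl)-1,3-dioxolane-4-carbaldehyde
Conditions: Dess–Martin periodinane, CH2Cl2, 0 °C to rt; used at once
Reagents that add atoms: none
Why: Dess–Martin oxidation gives the α-alkoxy aldehyde under near-neutral conditions without epimerisation at C4 (the descriptor changes only because CHO outranks C5).

Step 16
Reactants: 13 7-[(3E)-5-chloro-4-methylpent-3-en-1-yl]-1,4-dimethoxy-2-methylnaphthalene; 20 (4S,5S)-2,2,5-trimethyl-5-(4-methylpent-3-en-1-yl)-1,3-dioxolane-4-carbaldehyde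
Product: 22 (3E)-6-(5,8-dimethoxy-7-methylnaphthalen-2-yl)-3-methyl-1-[(4R,5S)-2,2,5-trimethyl-5-(4-methylpent-3-en-1-yl)-1,3-dioxolan-4-yl]hex-3-en-1-ol (both C1 epimers), via allylbarium chloride reagent 21 (not isolated)
Conditions: BaI2, Li(C12H10) (lithium biphenylide, 2 equiv), THF, rt; 13 (1.3 equiv), −78 °C; then 20, −78 °C; aq. NH4Cl
Reagents that add atoms: none
Why: Carbonyl allylation with an allylbarium reagent: oxidative addition of active zerovalent barium into the allylic chloride at −78 °C gives a configurationally stable allylbarium that adds to the aldehyde through its α-carbon with retention of the E geometry, joining fragments A and B, and the new carbinol centre is an epimer mixture that is removed in step 18.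

Step 17
Reactants: 22 (3E)-6-(5,8-dimethoxy-7-methylnaphthalen-2-yl)-3-methyl-1-[(4R,5S)-2,2,5-trimethyl-5-(4-methylpent-3-en-1-yl)-1,3-dioxolan-4-yl]hex-3-en-1-ol
Product: 23 O-{(3E)-6-(5,8-dimethoxy-7-methylnaphthalen-2-yl)-3-methyl-1-[(4R,5S)-2,2,5-trimethyl-5-(4-methylpent-3-en-1-yl)-1,3-dioxolan-4-yl]hex-3-en-1-yl} 1H-imidazole-1-carbothioate
Conditions: 1,1'-thiocarbonyldiimidazole, DMAP (cat.), toluene, 80 °C
Reagents that add atoms: 1,1'-thiocarbonyldiimidazole, S=C(n1ccnc1)n1ccnc1
Why: Acyl-transfer thiocarbonylation of the secondary alcohol gives the imidazolyl thiocarbonate needed for radical deoxygenation.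

Step 18
Reactants: 23 O-{(3E)-6-(5,8-dimethoxy-7-methylnaphthalen-2-yl)-3-methyl-1-[(4R,5S)-2,2,5-trimethyl-5-(4-methylpent-3-en-1-yl)-1,3-dioxolan-4-yl]hex-3-en-1-yl} 1H-imidazole-1-carbothioate
Product: 24 7-{(3E)-4-methyl-6-[(4R,5S)-2,2,5-trimethyl-5-(4-methylpent-3-en-1-yl)-1,3-dioxolan-4-yl]hex-3-en-1-yl}-1,4-dimethoxy-2-methylnaphthalene
Conditions: Bu3SnH (2 equiv), AIBN (cat.), toluene, 100 °C
Reagents that add atoms: none
Why: Barton–McCombie deoxygenation: the stannyl radical adds to C=S, β-scission gives a secondary alkyl radical that abstracts hydrogen from Bu3SnH faster than it can cyclise, and the two dioxolane stereocentres are not involved.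

Step 19
Reactants: 24 7-{(3E)-4-methyl-6-[(4R,5S)-2,2,5-trimethyl-5-(4-methylpent-3-en-1-yl)-1,3-dioxolan-4-yl]hex-3-en-1-yl}-1,4-dimethoxy-2-methylnaphthalene
Product: 25 (6S,7R,10E)-13-(5,8-dimethoxy-7-methylnaphthalen-2-yl)-2,6,10-trimethyltrideca-2,10-diene-6,7-diol
Conditions: 1 M HCl (aq.), THF, rt
Reagents that add atoms: none
Why: Acid-catalysed acetal hydrolysis under dilute conditions frees the diol without hydration or cyclisation of the trisubstituted olefins.

Step 20
Reactants: 25 (6S,7R,10E)-13-(5,8-dimethoxy-7-methylnaphthalen-2-yl)-2,6,10-trimethyltrideca-2,10-diene-6,7-diol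
Product: 26 (6S,7R,10E)-13-(5,8-dimethoxy-7-methylnaphthalen-2-yl)-6-hydroxy-2,6,10-trimethyltrideca-2,10-dien-7-yl acetate
Conditions: Ac2O (1.2 equiv), pyridine, DMAP (cat.), CH2Cl2, 0 °C
Reagents that add atoms: acetic anhydride, CC(=O)OC(C)=O
Why: Nucleophile-catalysed acylation is selective for the secondary hydroxyl because the tertiary hydroxyl is too hindered to react at 0 °C.

Step 21
Reactants: 26 (6S,7R,10E)-13-(5,8-dimethoxy-7-methylnaphthalen-2-yl)-6-hydroxy-2,6,10-trimethyltrideca-2,10-dien-7-yl acetate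
Product: 27 chabrolonaphthoquinone B
Conditions: (NH4)2Ce(NO3)6 (2.5 equiv), MeCN/H2O (3:1), 0 °C
Reagents that add atoms: water, O
Why: Oxidative demethylation by tetravalent cerium: two single-electron oxidations of the electron-rich dimethoxynaphthalene and addition of water release methanol and the 1,4-quinone, leaving the acetate, the tertiary alcohol and the olefins untouched.

## Compound list

1 | 7-bromo-3,4-dihydronaphthalen-1(2H)-one (7-bromo-1-tetralone) | O=C1CCCc2ccc(Br)cc21 | starting material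
2 | lithium 7-bromo-3,4-dihydronaphthalen-1-olate (lithium enolate of 1) | [Li]OC1=CCCc2ccc(Br)cc12 | intermediate
3 | 7-bromo-2-methyl-3,4-dihydronaphthalen-1(2H)-one (racemic) | CC1CCc2ccc(Br)cc2C1=O | intermediate
4 | 2,7-dibromo-2-methyl-3,4-dihydronaphthalen-1(2H)-one (racemic) | CC1(Br)CCc2ccc(Br)cc2C1=O | intermediate
5 | 7-bromo-2-methylnaphthalen-1(4H)-one | CC1=CCc2ccc(Br)cc2C1=O | intermediate
6 | 7-bromo-2-methylnaphthalen-1-ol | Cc1ccc2ccc(Br)cc2c1O | intermediate
7 | 7-bromo-2-methylnaphthalene-1,4-dione | CC1=CC(=O)c2ccc(Br)cc2C1=O | intermediate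
8 | 7-bromo-2-methylnaphthalene-1,4-diol | Cc1cc(O)c2ccc(Br)cc2c1O | intermediate
9 | 7-bromo-1,4-dimethoxy-2-methylnaphthalene | Brc1ccc2c(OC)cc(C)c(OC)c2c1 | intermediate
10 | 3-(5,8-dimethoxy-7-methylnaphthalen-2-yl)propanal | O=CCCc1ccc2c(OC)cc(C)c(OC)c2c1 | intermediate
11 | ethyl (2E)-5-(5,8-dimethoxy-7-methylnaphthalen-2-yl)-2-methylpent-2-enoate | CCOC(=O)/C(C)=C/CCc1ccc2c(OC)cc(C)c(OC)c2c1 | intermediate
12 | (2E)-5-(5,8-dimethoxy-7-methylnaphthalen-2-yl)-2-methylpent-2-en-1-ol | OC/C(C)=C/CCc1ccc2c(OC)cc(C)c(OC)c2c1 | intermediate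
13 | 7-[(3E)-5-chloro-4-methylpent-3-en-1-yl]-1,4-dimethoxy-2-methylnaphthalene | ClC/C(C)=C/CCc1ccc2c(OC)cc(C)c(OC)c2c1 | intermediate
14 | geraniol, (2E)-3,7-dimethylocta-2,6-dien-1-ol | CC(C)=CCC/C(C)=C/CO | starting material
15 | [(2R,3R)-3-methyl-3-(4-methylpent-3-en-1-yl)oxiran-2-yl]methanol | OC[C@H]1O[C@]1(C)CCC=C(C)C | intermediate
16 | tert-butyl{[(2R,3R)-3-methyl-3-(4-methylpent-3-en-1-yl)oxiran-2-yl]methoxy}diphenylsilane | CC(C)(C)[Si](OC[C@H]1O[C@]1(C)CCC=C(C)C)(c1ccccc1)c1ccccc1 | intermediate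
17 | (2R,3S)-1-{[tert-butyl(diphenyl)silyl]oxy}-3,7-dimethyloct-6-ene-2,3-diol | CC(C)(C)[Si](OC[C@@H](O)[C@@](C)(O)CCC=C(C)C)(c1ccccc1)c1ccccc1 | intermediate
18 | tert-butyl{[(4R,5S)-2,2,5-trimethyl-5-(4-methylpent-3-en-1-yl)-1,3-dioxolan-4-yl]methoxy}diphenylsilane | CC(C)(C)[Si](OC[C@H]1OC(C)(C)O[C@@]1(C)CCC=C(C)C)(c1ccccc1)c1ccccc1 | intermediate
19 | [(4R,5S)-2,2,5-trimethyl-5-(4-methylpent-3-en-1-yl)-1,3-dioxolan-4-yl]methanol | OC[C@H]1OC(C)(C)O[C@@]1(C)CCC=C(C)C | intermediate
20 | (4S,5S)-2,2,5-trimethyl-5-(4-methylpent-3-en-1-yl)-1,3-dioxolane-4-carbaldehyde | O=C[C@H]1OC(C)(C)O[C@@]1(C)CCC=C(C)C | intermediate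
21 | chlorido[(2E)-5-(5,8-dimethoxy-7-methylnaphthalen-2-yl)-2-methylpent-2-en-1-yl]barium | Cl[Ba]C/C(C)=C/CCc1ccc2c(OC)cc(C)c(OC)c2c1 | intermediate
22 | (3E)-6-(5,8-dimethoxy-7-methylnaphthalen-2-yl)-3-methyl-1-[(4R,5S)-2,2,5-trimethyl-5-(4-methylpent-3-en-1-yl)-1,3-dioxolan-4-yl]hex-3-en-1-ol (both C1 epimers) | OC(C/C(C)=C/CCc1ccc2c(OC)cc(C)c(OC)c2c1)[C@H]1OC(C)(C)O[C@@]1(C)CCC=C(C)C | intermediate
23 | O-{(3E)-6-(5,8-dimethoxy-7-methylnaphthalen-2-yl)-3-methyl-1-[(4R,5S)-2,2,5-trimethyl-5-(4-methylpent-3-en-1-yl)-1,3-dioxolan-4-yl]hex-3-en-1-yl} 1H-imidazole-1-carbothioate (both C1 epimers) | S=C(OC(C/C(C)=C/CCc1ccc2c(OC)cc(C)c(OC)c2c1)[C@H]1OC(C)(C)O[C@@]1(C)CCC=C(C)C)n1ccnc1 | intermediate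
24 | 7-{(3E)-4-methyl-6-[(4R,5S)-2,2,5-trimethyl-5-(4-methylpent-3-en-1-yl)-1,3-dioxolan-4-yl]hex-3-en-1-yl}-1,4-dimethoxy-2-methylnaphthalene | C(C/C(C)=C/CCc1ccc2c(OC)cc(C)c(OC)c2c1)[C@H]1OC(C)(C)O[C@@]1(C)CCC=C(C)C | intermediate
25 | (6S,7R,10E)-13-(5,8-dimethoxy-7-methylnaphthalen-2-yl)-2,6,10-trimethyltrideca-2,10-diene-6,7-diol | O[C@H](CC/C(C)=C/CCc1ccc2c(OC)cc(C)c(OC)c2c1)[C@@](C)(O)CCC=C(C)C | intermediate
26 | (6S,7R,10E)-13-(5,8-dimethoxy-7-methylnaphthalen-2-yl)-6-hydroxy-2,6,10-trimethyltrideca-2,10-dien-7-yl acetate | CC(=O)O[C@H](CC/C(C)=C/CCc1ccc2c(OC)cc(C)c(OC)c2c1)[C@@](C)(O)CCC=C(C)C | intermediate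
27 | chabrolonaphthoquinone B, (6S,7R,10E)-6-hydroxy-2,6,10-trimethyl-13-(7-methyl-5,8-dioxo-5,8-dihydronaphthalen-2-yl)trideca-2,10-dien-7-yl acetate | CC(=O)O[C@H](CC/C(C)=C/CCc1ccc2c(c1)C(=O)C(C)=CC2=O)[C@@](C)(O)CCC=C(C)C | target

## Step count and risks

Total step count: 21 (steps 1–9 for fragment A, steps 10–15 for fragment B, steps 16–21 for union and end game).
Longest linear sequence: 15 steps (1 to 27 through steps 1–9 and 16–21); the geraniol branch reaches aldehyde 20 in 6 steps.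

The three steps most likely to fail:

Step 16 (allylbarium addition). The risks are Wurtz coupling of chloride 13, some γ-attack giving the branched alcohol, and the handling of active barium on small scale. The fallback sets out from 13 and 19 and comes back at 24, replacing steps 15 to 18 by a sulfone alkylation. Chloride 13 is treated with PhSO2Na in DMF to give 7-[(3E)-5-(benzenesulfonyl)-4-methylpent-3-en-1-yl]-1,4-dimethoxy-2-methylnaphthalene F1. Alcohol 19 is converted with I2, PPh3 and imidazole into (4S,5S)-4-(iodomethyl)-2,2,5-trimethyl-5-(4-methylpent-3-en-1-yl)-1,3-dioxolane F2. F1 is lithiated (n-BuLi, THF/HMPA, −78 °C) and alkylated by F2 to give 7-{(3E)-5-(benzenesulfonyl)-4-methyl-6-[(4R,5S)-2,2,5-trimethyl-5-(4-methylpent-3-en-1-yl)-1,3-dioxolan-4-yl]hex-3-en-1-yl}-1,4-dimethoxy-2-methylnaphthalene F3 as a mixture of epimers at the sulfone carbon. Reductive desulfonylation of F3 (LiBHEt3, PdCl2(dppp) cat., THF, 0 °C) gives 24.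

Step 6 (Heck reaction with allyl alcohol). The risks are formation of the branched 2-aryl aldehyde and aldol self-condensation of 10 under the basic conditions. The fallback sets out from 9 and comes back at 10. Heck coupling of 9 with ethyl acrylate (Pd(OAc)2, P(o-tolyl)3, Et3N, DMF, 100 °C) gives ethyl (2E)-3-(5,8-dimethoxy-7-methylnaphthalen-2-yl)prop-2-enoate F4. Hydrogenation (H2, Pd/C, EtOAc) gives ethyl 3-(5,8-dimethoxy-7-methylnaphthalen-2-yl)propanoate F5, and partial reduction of F5 (iBu2AlH, 1.1 equiv, CH2Cl2, −78 °C) gives 10.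

Step 12 (epoxide hydrolysis). Any attack of water at C2, or ionisation at C3, would erode the enantiomeric and diastereomeric purity of the diol. The fallback sets out from 15 and comes back at 17, and uses a titanium-templated opening of the free epoxy alcohol. Treatment of 15 with Ti(OiPr)4 and PhCO2H in CH2Cl2 opens the chelated epoxide at C3 with inversion to give (2R,3S)-1,2-dihydroxy-3,7-dimethyloct-6-en-3-yl benzoate F6. Selective silylation of the primary hydroxyl (t-BuPh2SiCl, imidazole) gives (2R,3S)-1-{[tert-butyl(diphenyl)silyl]oxy}-2-hydroxy-3,7-dimethyloct-6-en-3-yl benzoate F7, and methanolysis of the benzoate (K2CO3, MeOH) gives 17.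

## Further compounds

F1 | step 16 | 7-[(3E)-5-(benzenesulfonyl)-4-methylpent-3-en-1-yl]-1,4-dimethoxy-2-methylnaphthalene | O=S(=O)(C/C(C)=C/CCc1ccc2c(OC)cc(C)c(OC)c2c1)c1ccccc1
F2 | step 16 | (4S,5S)-4-(iodomethyl)-2,2,5-trimethyl-5-(4-methylpent-3-en-1-yl)-1,3-dioxolane | IC[C@H]1OC(C)(C)O[C@@]1(C)CCC=C(C)C
F3 | step 16 | 7-{(3E)-5-(benzenesulfonyl)-4-methyl-6-[(4R,5S)-2,2,5-trimethyl-5-(4-methylpent-3-en-1-yl)-1,3-dioxolan-4-yl]hex-3-en-1-yl}-1,4-dimethoxy-2-methylnaphthalene (epimers at the sulfone carbon) | O=S(=O)(C(C[C@H]1OC(C)(C)O[C@@]1(C)CCC=C(C)C)/C(C)=C/CCc1ccc2c(OC)cc(C)c(OC)c2c1)c1ccccc1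
F4 | step 6 | ethyl (2E)-3-(5,8-dimethoxy-7-methylnaphthalen-2-yl)prop-2-enoate | CCOC(=O)/C=C/c1ccc2c(OC)cc(C)c(OC)c2c1
F5 | step 6 | ethyl 3-(5,8-dimethoxy-7-methylnaphthalen-2-yl)propanoate | CCOC(=O)CCc1ccc2c(OC)cc(C)c(OC)c2c1
F6 | step 12 | (2R,3S)-1,2-dihydroxy-3,7-dimethyloct-6-en-3-yl benzoate | OC[C@@H](O)[C@@](C)(OC(=O)c1ccccc1)CCC=C(C)C
F7 | step 12 | (2R,3S)-1-{[tert-butyl(diphenyl)silyl]oxy}-2-hydroxy-3,7-dimethyloct-6-en-3-yl benzoate | CC(C)(C)[Si](OC[C@@H](O)[C@@](C)(OC(=O)c1ccccc1)CCC=C(C)C)(c1ccccc1)c1ccccc1
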